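**Remark.** (−)-Epicatechin, phloroglucinol, 3,4-bis(benzyloxy)benzaldehyde and 3,4,5-tris(benzyloxy)benzoic acid are taken as commercial. Flavan numbering is used; "upper unit" is the unit whose C4 carries the interflavan bond, and 4β means trans to the C3 oxygen of that unit.

## Retrosynthetic overview

1. The target is (−)-epicatechin gallate-(4β→6)-(−)-epicatechin gallate; the last operations are global hydrogenolysis of benzyl ethers and one double galloylation of the two C3 hydroxyls.
2. Key disconnection: ring C of the lower unit is opened at C4–C4a and O1–C2, giving a phenol (the upper unit carrying a 2,6-bis(benzyloxy)-4-hydroxyphenyl ring at C4) and an (R)-aryl oxiranyl ketone that supplies C4–C3–C2 and ring B. The forward reaction is a reductive (3+3) annulation.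
3. Enabling feature: ring A of the lower unit is a phloroglucinol ring. C4a lies between the oxygen-bearing C5 and C8a, and O1 sits on C8a, so C4a/O1 are an adjacent C,O-bis-nucleophile. C2 carries the electron-rich ring B, so it can be an aryl ketone and then an oxocarbenium ion. In the precursor only the oxygen para to the interflavan carbon is free and the two ring carbons ortho to it are equivalent, which fixes the 4→6 connectivity.
4. The phenol comes from (−)-epicatechin (both stereocentres bought): benzylation, DDQ oxidation at C4, Friedel–Crafts capture of the C4 cation by symmetrical phloroglucinol (sets 4β), then steric differentiation of the para oxygen.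
5. Ring order: rings A, C and B of the upper unit are bought; the phloroglucinol ring (future ring A of the lower unit) is attached next; ring C of the lower unit closes last. Its C3 comes from a Sharpless kinetic resolution and its C2 is relayed from C3.

Key step: step 10

## Route

Step 1
Reactants: 1 (−)-epicatechin
Product: 2 5,7,3',4'-tetra-O-benzyl-(−)-epicatechin
Conditions: BnBr (4.4 equiv), K2CO3, DMF, 0 °C → rt
Reagents that add atoms: benzyl bromide, BrCc1ccccc1
Why: Williamson O-benzylation of the four phenolic hydroxyls with K2CO3 should leave the far less acidic secondary C3 hydroxyl free; the two stereocentres are bought and not touched.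

Step 2
Reactants: 2 5,7,3',4'-tetra-O-benzyl-(−)-epicatechin
Product: 3 4β-(2-ethoxyethoxy)-5,7,3',4'-tetra-O-benzyl-(−)-epicatechin
Conditions: DDQ (2 equiv), 2-ethoxyethanol, CH2Cl2, rt
Reagents that add atoms: 2-ethoxyethanol, CCOCCO
Why: DDQ abstracts hydride from the benzylic C4 (cation stabilised by the 5- and 7-benzyloxy groups) and the alcohol traps it trans to the C3 hydroxyl, a known oxidative C4 etherification of benzylated flavan-3-ols; this centre is re-ionised in step 3.

Step 3
Reactants: 3 4β-(2-ethoxyethoxy)-5,7,3',4'-tetra-O-benzyl-(−)-epicatechin; 4 phloroglucinol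
Product: 5 4β-(2,4,6-trihydroxyphenyl)-5,7,3',4'-tetra-O-benzyl-(−)-epicatechin
Conditions: 4 (6 equiv), BF3·OEt2 (1 equiv), 1,4-dioxane/CH2Cl2, 0 °C
Reagents that add atoms: none
Why: Friedel–Crafts alkylation: BF3 ionises the C4 ether and the symmetrical phloroglucinol (excess, no regiochemical question) should attack the benzylic cation anti to the C3 hydroxyl and the C2 aryl group, setting the 4β (3,4-trans) centre as in the acid-mediated phloroglucinol capture of procyanidin cations.

Step 4
Reactants: 5 4β-(2,4,6-trihydroxyphenyl)-5,7,3',4'-tetra-O-benzyl-(−)-epicatechin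
Product: 6 4β-[2,6-dihydroxy-4-(triisopropylsilyloxy)phenyl]-5,7,3',4'-tetra-O-benzyl-(−)-epicatechin
Conditions: TIPSCl (1.05 equiv), imidazole (1.1 equiv), DMF, −20 °C
Reagents that add atoms: triisopropylsilyl chloride, CC(C)[Si](Cl)(C(C)C)C(C)C
Why: Silylation with the bulky chloride should select the only phenolic hydroxyl that is not ortho to the flavan-4-yl group (steric differentiation; the hindered secondary C3 hydroxyl is slower still), and this choice later decides the 4→6 connectivity.

Step 5
Reactants: 6 4β-[2,6-dihydroxy-4-(triisopropylsilyloxy)phenyl]-5,7,3',4'-tetra-O-benzyl-(−)-epicatechin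
Product: 7 4β-[2,6-bis(benzyloxy)-4-(triisopropylsilyloxy)phenyl]-5,7,3',4'-tetra-O-benzyl-(−)-epicatechin
Conditions: BnBr (2.4 equiv), K2CO3, acetone, 50 °C
Reagents that add atoms: benzyl bromide, BrCc1ccccc1
Why: Williamson benzylation of the two equivalent remaining phenols in a polar aprotic medium (favouring O- over C-alkylation); the aryl TIPS ether and the secondary alcohol should survive K2CO3 in acetone.

Step 6
Reactants: 7 4β-[2,6-bis(benzyloxy)-4-(triisopropylsilyloxy)phenyl]-5,7,3',4'-tetra-O-benzyl-(−)-epicatechin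
Product: 8 4β-[2,6-bis(benzyloxy)-4-hydroxyphenyl]-5,7,3',4'-tetra-O-benzyl-(−)-epicatechin
Conditions: TBAF (1.1 equiv), AcOH (1.1 equiv), THF, 0 °C
Reagents that add atoms: none
Why: Fluoride cleaves the aryl Si–O bond selectively (benzyl ethers are inert) and acetic acid buffers the liberated phenoxide.

Step 7
Reactants: 9 3,4-bis(benzyloxy)benzaldehyde
Product: 10 rac-1-[3,4-bis(benzyloxy)phenyl]prop-2-en-1-ol
Conditions: CH2=CHMgBr (1.2 equiv), THF, −78 → 0 °C
Reagents that add atoms: vinylmagnesium bromide, C=C[Mg]Br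
Why: Grignard 1,2-addition to the aldehyde gives the racemic secondary allylic alcohol needed for kinetic resolution.

Step 8
Reactants: 10 rac-1-[3,4-bis(benzyloxy)phenyl]prop-2-en-1-ol
Product: 11 (S)-[3,4-bis(benzyloxy)phenyl][(2R)-oxiran-2-yl]methanol (erythro)
Conditions: Ti(OiPr)4 (10 mol %), L-(+)-diisopropyl tartrate (15 mol %), t-BuOOH (0.6 equiv), 4 Å molecular sieves, CH2Cl2, −20 °C
Reagents that add atoms: tert-butyl hydroperoxide, CC(C)(C)OO
Why: Sharpless asymmetric epoxidation under kinetic resolution: with L-(+)-tartrate the (R)-alcohol should be epoxidised fast and erythro-selectively (the (S)-alcohol is left), which sets the epoxide carbon that becomes C3 of the lower unit.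

Step 9
Reactants: 11 (S)-[3,4-bis(benzyloxy)phenyl][(2R)-oxiran-2-yl]methanol
Product: 12 [3,4-bis(benzyloxy)phenyl][(2R)-oxiran-2-yl]methanone
Conditions: activated MnO2 (excess), CH2Cl2, rt
Reagents that add atoms: none
Why: MnO2 oxidises the benzylic alcohol under neutral conditions that should spare the acid-sensitive epoxide; the epoxide stereocentre is not readily enolisable and should be kept.

Step 10
Reactants: 8 4β-[2,6-bis(benzyloxy)-4-hydroxyphenyl]-5,7,3',4'-tetra-O-benzyl-(−)-epicatechin; 12 [3,4-bis(benzyloxy)phenyl][(2R)-oxiran-2-yl]methanone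
Product: 15 octa-O-benzyl procyanidin B5, via hydroxy ketone 13 (not isolated), via cyclic hemiketal 14 (not isolated)
Conditions: 12 (1.2 equiv), BF3·OEt2 (1.2 equiv), CH2Cl2, −40 → −10 °C; then Et3SiH (5 equiv), BF3·OEt2 (2 equiv), −40 → 0 °C
Reagents that add atoms: none
Why: Proposed new method: BF3 activates the epoxide of 12, and the ring carbon of 8 ortho to the free hydroxyl (activated by three oxygens; the two such carbons are equivalent) should open it at the unsubstituted CH2 terminus, because the carbonyl disfavours positive charge at the other epoxide carbon, which forms C4–C4a without touching the C3–O bond and gives 13; the free phenol then adds to the aryl ketone (O1–C2) to give 14, BF3 ionises it to the 2-aryl-4H-chromenylium ion and Et3SiH reduces that ion. The closest known reaction types are the Lewis-acid Friedel–Crafts opening of epoxides by electron-rich arenes (intramolecular with aryl glycidyl ethers to chroman-3-ols) and the Et3SiH/Lewis-acid reductive etherification of α-oxygenated 2'-hydroxydihydrochalcones to 2,3-cis-flavans; new is their intermolecular union in one flask with a terminal epoxy ketone. Ring C is closed by C-alkylation followed by 6-exo-trig addition of the phenol oxygen to the carbonyl and reductive loss of the hemiketal hydroxyl. C3 (R) comes unchanged from the epoxide, and C2 is set by substrate control: the C3 oxygen should sit pseudo-axial in the half-chair cation (avoiding allylic strain with the coplanar ring B) and hydride should enter on the opposite face, placing ring B cis to the C3 oxygen (2R). The step needs C- over O-alkylation (favoured by the non-basic Lewis-acidic medium and the very nucleophilic ring carbon), the 4→6 over the 4→8 mode (secured because only the oxygen para to the interflavan carbon is free) and survival of the acid-labile interflavan bond (low temperature, aprotic solvent).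

Step 11
Reactants: 15 octa-O-benzyl procyanidin B5; 16 3,4,5-tris(benzyloxy)benzoic acid
Product: 17 octa-O-benzyl procyanidin B5 3,3'-bis[3,4,5-tris(benzyloxy)benzoate]
Conditions: 16 (4 equiv), DCC (4 equiv), DMAP (cat.), CH2Cl2, rt
Reagents that add atoms: none
Why: Steglich esterification with excess acid should acylate both hindered secondary hydroxyls in one step, as in the bis-galloylation of benzylated procyanidin dimers; acylation at oxygen touches no stereocentre.

Step 12
Reactants: 17 octa-O-benzyl procyanidin B5 3,3'-bis[3,4,5-tris(benzyloxy)benzoate]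
Product: 18 procyanidin B5 3,3'-di-O-gallate
Conditions: H2 (1 atm), Pd(OH)2/C, THF/MeOH/H2O, rt
Reagents that add atoms: none
Why: Catalytic hydrogenolysis should remove all fourteen benzyl ethers while the esters, the pyran C–O bonds and the interflavan bond are kept, as in the final step of benzylated procyanidin gallate syntheses.

## Compound list

1 | (−)-epicatechin, (2R,3R) | O[C@@H]1Cc2c(O)cc(O)cc2O[C@@H]1c1ccc(O)c(O)c1 | starting material
2 | 5,7,3',4'-tetra-O-benzyl-(−)-epicatechin | O[C@@H]1Cc2c(OCc3ccccc3)cc(OCc3ccccc3)cc2O[C@@H]1c1ccc(OCc2ccccc2)c(OCc2ccccc2)c1 | intermediate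
3 | 4β-(2-ethoxyethoxy)-5,7,3',4'-tetra-O-benzyl-(−)-epicatechin (ether trans to the C3 hydroxyl) | O[C@@H]1[C@@H](OCCOCC)c2c(OCc3ccccc3)cc(OCc3ccccc3)cc2O[C@@H]1c1ccc(OCc2ccccc2)c(OCc2ccccc2)c1 | intermediate
4 | phloroglucinol (benzene-1,3,5-triol) | Oc1cc(O)cc(O)c1 | starting material
5 | 4β-(2,4,6-trihydroxyphenyl)-5,7,3',4'-tetra-O-benzyl-(−)-epicatechin (aryl trans to the C3 hydroxyl) | O[C@@H]1[C@@H](c2c(O)cc(O)cc2O)c2c(OCc3ccccc3)cc(OCc3ccccc3)cc2O[C@@H]1c1ccc(OCc2ccccc2)c(OCc2ccccc2)c1 | intermediate
6 | 4β-[2,6-dihydroxy-4-(triisopropylsilyloxy)phenyl]-5,7,3',4'-tetra-O-benzyl-(−)-epicatechin | O[C@@H]1[C@@H](c2c(O)cc(O[Si](C(C)C)(C(C)C)C(C)C)cc2O)c2c(OCc3ccccc3)cc(OCc3ccccc3)cc2O[C@@H]1c1ccc(OCc2ccccc2)c(OCc2ccccc2)c1 | intermediate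
7 | 4β-[2,6-bis(benzyloxy)-4-(triisopropylsilyloxy)phenyl]-5,7,3',4'-tetra-O-benzyl-(−)-epicatechin | O[C@@H]1[C@@H](c2c(OCc3ccccc3)cc(O[Si](C(C)C)(C(C)C)C(C)C)cc2OCc2ccccc2)c2c(OCc3ccccc3)cc(OCc3ccccc3)cc2O[C@@H]1c1ccc(OCc2ccccc2)c(OCc2ccccc2)c1 | intermediate
8 | 4β-[2,6-bis(benzyloxy)-4-hydroxyphenyl]-5,7,3',4'-tetra-O-benzyl-(−)-epicatechin | O[C@@H]1[C@@H](c2c(OCc3ccccc3)cc(O)cc2OCc2ccccc2)c2c(OCc3ccccc3)cc(OCc3ccccc3)cc2O[C@@H]1c1ccc(OCc2ccccc2)c(OCc2ccccc2)c1 | intermediate
9 | 3,4-bis(benzyloxy)benzaldehyde | O=Cc1ccc(OCc2ccccc2)c(OCc2ccccc2)c1 | starting material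
10 | rac-1-[3,4-bis(benzyloxy)phenyl]prop-2-en-1-ol | C=CC(O)c1ccc(OCc2ccccc2)c(OCc2ccccc2)c1 | intermediate
11 | (S)-[3,4-bis(benzyloxy)phenyl][(2R)-oxiran-2-yl]methanol (erythro) | C1[C@@H](O1)[C@H](c1ccc(OCc2ccccc2)c(OCc2ccccc2)c1)O | intermediate
12 | [3,4-bis(benzyloxy)phenyl][(2R)-oxiran-2-yl]methanone | C1[C@@H](O1)C(=O)c1ccc(OCc2ccccc2)c(OCc2ccccc2)c1 | intermediate
13 | hydroxy ketone: 8 carrying, on the ring carbon ortho to its free hydroxyl, a (2R)-3-[3,4-bis(benzyloxy)phenyl]-2-hydroxy-3-oxopropyl chain | O[C@@H]1[C@@H](c2c(OCc3ccccc3)cc(O)c(C[C@@H](O)C(=O)c3ccc(OCc4ccccc4)c(OCc4ccccc4)c3)c2OCc2ccccc2)c2c(OCc3ccccc3)cc(OCc3ccccc3)cc2O[C@@H]1c1ccc(OCc2ccccc2)c(OCc2ccccc2)c1 | intermediate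
14 | cyclic hemiketal: the 2-hydroxy derivative of 15 at C2 of the lower unit (3R, both C2 epimers) | O[C@@H]1[C@@H](c2c(OCc3ccccc3)cc3c(c2OCc2ccccc2)C[C@@H](O)C(O)(c2ccc(OCc4ccccc4)c(OCc4ccccc4)c2)O3)c2c(OCc3ccccc3)cc(OCc3ccccc3)cc2O[C@@H]1c1ccc(OCc2ccccc2)c(OCc2ccccc2)c1 | intermediate
15 | octa-O-benzyl procyanidin B5: 5,7,3',4'-tetra-O-benzyl-(−)-epicatechin-(4β→6)-5,7,3',4'-tetra-O-benzyl-(−)-epicatechin | O[C@@H]1[C@@H](c2c(OCc3ccccc3)cc3c(c2OCc2ccccc2)C[C@@H](O)[C@@H](c2ccc(OCc4ccccc4)c(OCc4ccccc4)c2)O3)c2c(OCc3ccccc3)cc(OCc3ccccc3)cc2O[C@@H]1c1ccc(OCc2ccccc2)c(OCc2ccccc2)c1 | intermediate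
16 | 3,4,5-tris(benzyloxy)benzoic acid | OC(=O)c1cc(OCc2ccccc2)c(OCc2ccccc2)c(OCc2ccccc2)c1 | starting material
17 | octa-O-benzyl procyanidin B5 3,3'-bis[3,4,5-tris(benzyloxy)benzoate] | O=C(O[C@@H]1[C@@H](c2c(OCc3ccccc3)cc3c(c2OCc2ccccc2)C[C@@H](OC(=O)c2cc(OCc4ccccc4)c(OCc4ccccc4)c(OCc4ccccc4)c2)[C@@H](c2ccc(OCc4ccccc4)c(OCc4ccccc4)c2)O3)c2c(OCc3ccccc3)cc(OCc3ccccc3)cc2O[C@@H]1c1ccc(OCc2ccccc2)c(OCc2ccccc2)c1)c1cc(OCc2ccccc2)c(OCc2ccccc2)c(OCc2ccccc2)c1 | intermediate
18 | procyanidin B5 3,3'-di-O-gallate | O=C(O[C@@H]1[C@@H](c2c(O)cc3c(c2O)C[C@@H](OC(=O)c2cc(O)c(O)c(O)c2)[C@@H](c2ccc(O)c(O)c2)O3)c2c(O)cc(O)cc2O[C@@H]1c1ccc(O)c(O)c1)c1cc(O)c(O)c(O)c1 | target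

## Step count and risks

Total steps: 12. Longest linear sequence: 9 steps (steps 1–6, then 10–12); steps 7–9 form the second branch.

**Step 10 (Proposed new method).** What may go wrong:
- O-alkylation of the phenol or of the secondary hydroxyl by the activated epoxide instead of ring C-alkylation;
- acid-induced heterolysis of the interflavan bond followed by silane capture;
- enolisation of the α-hydroxy ketone with erosion of C3;
- poor facial selectivity of hydride delivery, or over-reduction of the aryl ketone.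

Fallback with known chemistry: it sets out from 8 and 11. A Mitsunobu etherification (DIAD, PPh3, toluene, 0 °C) of the free phenol of 8 with the benzylic alcohol of 11 should give, with inversion at the carbinol carbon, the epoxy aryl ether 4β-{2,6-bis(benzyloxy)-4-[(R)-[3,4-bis(benzyloxy)phenyl][(2R)-oxiran-2-yl]methoxy]phenyl}-5,7,3',4'-tetra-O-benzyl-(−)-epicatechin F1. A Lewis-acid 6-endo epoxide–arene cyclisation of this aryl glycidyl-type ether (BF3·OEt2, CH2Cl2, −78 °C, or AuCl3/AgOTf in catalytic amounts) should then form C4–C4a at the epoxide CH2. The fallback comes back to the route at 15; here C2 is set by the SN2 inversion and C3 again by the epoxide.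

**Step 4.** What may go wrong: insufficient site selectivity of the silylation (reaction at a hydroxyl ortho to the flavanyl group, or double silylation), which would carry the wrong free oxygen forward and lead to the 4→8 mode of ring closure.

Fallback: it sets out from 3 and replaces steps 3–6 by one direct Friedel–Crafts coupling of the C4 cation with commercial 3,5-bis(benzyloxy)phenol (TMSOTf, CH2Cl2, −78 → −40 °C). The product alkylated para to the free hydroxyl is 8 and would be separated by chromatography from the isomer alkylated ortho to it; regiochemistry then rests on separation and assignment instead of on protecting-group differentiation. It comes back to the route at 8 and makes no compound outside the compound list (F0).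

**Step 8.** What may go wrong: ionisation or rearrangement of the electron-rich benzylic epoxy alcohol under the titanium alkoxide conditions, or a low selectivity factor in the resolution.

Fallback: it sets out from 10. Oxidation with MnO2 should give 1-[3,4-bis(benzyloxy)phenyl]prop-2-en-1-one F2. Weitz–Scheffer epoxidation (H2O2, NaOH, MeOH, 0 °C) should give racemic [3,4-bis(benzyloxy)phenyl](oxiran-2-yl)methanone F3. Hydrolytic kinetic resolution with water (0.55 equiv) and the chiral [N,N'-bis(3,5-di-tert-butylsalicylidene)-1,2-cyclohexanediaminato]cobalt acetate complex (trivalent cobalt; the enantiomer of the catalyst that hydrolyses the (S)-epoxide) should leave the (R)-epoxy ketone. It comes back to the route at 12.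

## Further compounds

F1 | step 10 | 4β-{2,6-bis(benzyloxy)-4-[(R)-[3,4-bis(benzyloxy)phenyl][(2R)-oxiran-2-yl]methoxy]phenyl}-5,7,3',4'-tetra-O-benzyl-(−)-epicatechin | O[C@@H]1[C@@H](c2c(OCc3ccccc3)cc(O[C@H](c3ccc(OCc4ccccc4)c(OCc4ccccc4)c3)[C@H]3CO3)cc2OCc2ccccc2)c2c(OCc3ccccc3)cc(OCc3ccccc3)cc2O[C@@H]1c1ccc(OCc2ccccc2)c(OCc2ccccc2)c1
F0 | step 4 | none | none
F2 | step 8 | 1-[3,4-bis(benzyloxy)phenyl]prop-2-en-1-one | C=CC(=O)c1ccc(OCc2ccccc2)c(OCc2ccccc2)c1
F3 | step 8 | rac-[3,4-bis(benzyloxy)phenyl](oxiran-2-yl)methanone | O=C(C1CO1)c1ccc(OCc2ccccc2)c(OCc2ccccc2)c1
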